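**Plan**

1. Numbering used throughout (daucane): C1 = ring-fusion carbon with CH3, C2–C3 = CH2, C4 = carbinol carbon with isopropyl, C5 = ring-fusion CH, C6–C10 = the other carbons of the seven-membered ring; β = face of the C1 methyl.
2. Retrosynthesis: the two ester C–O bonds (C10 angelate, C6 4-hydroxybenzoate) are cut first and C10 is raised to the ketone; the seven-membered ring then holds the array O=C10–C9=C8(CH3)–C7–C6–OH, a δ-hydroxy enone, and this feature makes a ring-closing vinylogous aldol event possible.
3. That event is undone next: C6–C7 and the C8=C9 double bond are cut together, which opens the seven-membered ring to a cyclopentane with a formyl group on C5 and a 3-methylbut-3-enoyl group on C1 (alkene back at C7=C8).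
4. The cyclopentane is cut at C4–C5 (enamine aldol) to an acyclic keto aldehyde, the cleavage product of a cyclohexene used as a temporary ring; the cyclohexene is cut into methacrolein and 2-isopropylbuta-1,3-diene (Diels–Alder).
5. Forward order of rings: cyclohexene (made, then cleaved), cyclopentane, seven-membered ring; the C10 side chain is joined by a Grignard addition and the two esters come last.
6. Stereochemistry: C1 from the catalytic asymmetric Diels–Alder reaction; C4 and C5 from the (R)-proline aldol; C6 from the chair-like ring closure (oxygen away from the axial C1 methyl); C10 from hydride attack anti to the C1 methyl; the (Z)-alkene from angelic acid.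

Key step: step 7

Remark: in step 2 the oxazaborolidinium enantiomer is the one that gives the (S)-aldehyde 5, assumed here to be the catalyst from (S)-α,α-diphenylprolinol; if the sense is opposite, its mirror image is used.

**Route**

Step 1
Reactants: 1 3-methylbut-1-yne; 2 ethylene
Product: 3 2-(propan-2-yl)buta-1,3-diene
Conditions: RuCl2(=CHPh)(PCy3)(H2IMes) (second-generation Grubbs catalyst, 3 mol %), ethylene (4 bar), CH2Cl2, 25 °C
Reagents that add atoms: none
Why: Enyne cross-metathesis of a terminal alkyne with ethylene is an established entry to 2-substituted buta-1,3-dienes and the branched propargylic position should be tolerated; no stereocenter is formed.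

Step 2
Reactants: 3 2-(propan-2-yl)buta-1,3-diene; 4 methacrolein
Product: 5 (1S)-1-methyl-4-(propan-2-yl)cyclohex-3-ene-1-carbaldehyde
Conditions: N-protonated oxazaborolidine from (S)-α,α-diphenylprolinol and o-tolylboroxine, activated with Tf2NH (10 mol %), CH2Cl2, −78 °C → −40 °C
Reagents that add atoms: none
Why: Catalytic asymmetric Diels–Alder reaction in which the chiral boron Lewis acid binds the enal and shields one face while the 2-alkyl diene adds with "para" regiochemistry, which should set the quaternary center C1 as (S).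

Step 3
Reactants: 5 (1S)-1-methyl-4-(propan-2-yl)cyclohex-3-ene-1-carbaldehyde; 6 2-methylallylmagnesium chloride (CH2=C(CH3)CH2MgCl)
Product: 7 1-[(1S)-1-methyl-4-(propan-2-yl)cyclohex-3-en-1-yl]-3-methylbut-3-en-1-ol (both carbinol epimers)
Conditions: THF, −78 °C → 0 °C; then aq NH4Cl
Reagents that add atoms: none
Why: Grignard 1,2-addition of an allylic organomagnesium reagent to the neopentylic aldehyde should be fast; the new carbinol center (C10) is not controlled, which is harmless because it is oxidised in step 4.

Step 4
Reactants: 7 1-[(1S)-1-methyl-4-(propan-2-yl)cyclohex-3-en-1-yl]-3-methylbut-3-en-1-ol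
Product: 8 1-[(1S)-1-methyl-4-(propan-2-yl)cyclohex-3-en-1-yl]-3-methylbut-3-en-1-one
Conditions: Dess–Martin periodinane, CH2Cl2, 0 °C → 20 °C
Reagents that add atoms: none
Why: Dess–Martin oxidation of the secondary homoallylic alcohol under near-neutral conditions should give the β,γ-unsaturated ketone without moving the alkene into conjugation; both epimers converge and no stereocenter is formed.

Step 5
Reactants: 8 1-[(1S)-1-methyl-4-(propan-2-yl)cyclohex-3-en-1-yl]-3-methylbut-3-en-1-one
Product: 10 (3S)-3,7-dimethyl-3-(3-methylbut-3-enoyl)-6-oxooctanal, via epoxide 9 (not isolated)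
Conditions: m-CPBA (1.05 equiv), CH2Cl2, −20 °C → 0 °C; then H5IO6 (1.2 equiv), THF–H2O, 0 °C; used at once in step 6
Reagents that add atoms: meta-chloroperoxybenzoic acid, O=C(OO)c1cccc(Cl)c1; water, O
Why: Prilezhaev epoxidation should pick the electron-rich trisubstituted ring alkene over the 1,1-disubstituted alkene, and periodic acid then cleaves the epoxide through the diol (glycol cleavage) to the isopropyl ketone and the aldehyde, leaving C1 untouched.

Step 6
Reactants: 10 (3S)-3,7-dimethyl-3-(3-methylbut-3-enoyl)-6-oxooctanal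
Product: 11 (1R,2R,5S)-2-hydroxy-5-methyl-5-(3-methylbut-3-enoyl)-2-(propan-2-yl)cyclopentane-1-carbaldehyde
Conditions: (R)-proline (30 mol %), DMSO, 20 °C
Reagents that add atoms: none
Why: Proline-catalysed intramolecular enamine aldol addition in the 5-(enolexo)-exo-trig mode (aldehyde as donor, isopropyl ketone as acceptor), in which the (R)-catalyst should deliver the ketone to the enamine face that gives the required C5 configuration and the hydrogen-bonded transition state places the new C4 hydroxyl cis to the formyl group and the isopropyl group trans to it.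

Step 7
Reactants: 11 (1R,2R,5S)-2-hydroxy-5-methyl-5-(3-methylbut-3-enoyl)-2-(propan-2-yl)cyclopentane-1-carbaldehyde
Product: 14 4β,6α-dihydroxydauc-8-en-10-one, via bis-silyl dienol ether 12 (not isolated), via bis-silyl aldol ether 13 (not isolated)
Conditions: TMSOTf (3.5 equiv), i-Pr2NEt (2.5 equiv), CH2Cl2, −78 °C → −20 °C; then 1 M HCl, THF, 0 °C
Reagents that add atoms: none
Why: TMSOTf and the amine should first silylate the tertiary hydroxyl and convert the doubly activated C9 methylene of the β,γ-unsaturated ketone into silyl dienol ether 12, whose terminal carbon C7 then adds to the TMSOTf-activated aldehyde; collapse of the oxocarbenium ion gives enone 13 with the alkene now at C8=C9, and acid removes both silyl ethers. The closest known reaction type is the vinylogous Mukaiyama aldol addition with in situ enol silane formation, which here amounts to a carbonyl-ene reaction made regiospecific by the C10 carbonyl. The seven-membered ring closes in the 7-(enolendo)-exo-trig mode, whereas attack through C9 would be a 5-(enolendo)-exo-trig closure and is stereoelectronically disfavoured, which secures reaction at C7. The only new stereocenter, C6, should be set in a chair-like transition state in which the silylated carbonyl oxygen takes the pseudo-equatorial α position to avoid the syn-axial C1 methyl group, while the trans ring fusion is already fixed by C1 and C5 of 11. The step needs enolisation of the ketone in preference to the aldehyde, which is secured by the high acidity of the allylic C9–H next to the carbonyl and by the hindered tertiary C5–H between two fully substituted carbons.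

Step 8
Reactants: 14 4β,6α-dihydroxydauc-8-en-10-one; 15 4-[(tert-butyldimethylsilyl)oxy]benzoic acid
Product: 16 6α-{4-[(tert-butyldimethylsilyl)oxy]benzoyloxy}-4β-hydroxydauc-8-en-10-one
Conditions: DCC, DMAP (0.2 equiv), CH2Cl2, 0 °C → 20 °C
Reagents that add atoms: none
Why: Steglich esterification should acylate the equatorial secondary C6 hydroxyl with retention while the hindered tertiary C4 hydroxyl stays free.

Step 9
Reactants: 16 6α-{4-[(tert-butyldimethylsilyl)oxy]benzoyloxy}-4β-hydroxydauc-8-en-10-one
Product: 17 6α-{4-[(tert-butyldimethylsilyl)oxy]benzoyloxy}dauc-8-ene-4β,10β-diol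
Conditions: NaBH4, CeCl3·7H2O, MeOH, −78 °C
Reagents that add atoms: none
Why: Luche 1,2-reduction of the enone, in which hydride should reach C10 from the α face, anti to the axial methyl group on the neighbouring quaternary C1, to give the 10β allylic alcohol.

Step 10
Reactants: 17 6α-{4-[(tert-butyldimethylsilyl)oxy]benzoyloxy}dauc-8-ene-4β,10β-diol; 18 angelic acid ((Z)-2-methylbut-2-enoic acid)
Product: 20 10β-angeloyloxy-6α-{4-[(tert-butyldimethylsilyl)oxy]benzoyloxy}dauc-8-en-4β-ol, via mixed anhydride 19 (not isolated)
Conditions: 18, 2,4,6-trichlorobenzoyl chloride, Et3N, toluene, 20 °C; then 17, 80 °C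
Reagents that add atoms: none
Why: Yamaguchi-type esterification through the preformed mixed anhydride, without added nucleophilic catalyst, should acylate the neopentylic allylic hydroxyl with retention at C10 and without (Z) to (E) isomerisation of the angelate.

Step 11
Reactants: 20 10β-angeloyloxy-6α-{4-[(tert-butyldimethylsilyl)oxy]benzoyloxy}dauc-8-en-4β-ol
Product: 21 10β-angeloyloxy-6α-(4-hydroxybenzoyloxy)dauc-8-en-4β-ol (CNP0273650.10)
Conditions: TBAF (1.1 equiv), AcOH (1.2 equiv), THF, 0 °C
Reagents that add atoms: none
Why: Fluoride-mediated desilylation should cleave the aryl silyl ether much faster than it touches the carboxylic esters, and acetic acid buffers the phenoxide so that acyl migration and angelate isomerisation are avoided.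

**Compound list**

1 | 3-methylbut-1-yne | C#CC(C)C | starting material
2 | ethylene | C=C | starting material
3 | 2-(propan-2-yl)buta-1,3-diene | C=CC(=C)C(C)C | intermediate
4 | methacrolein (2-methylprop-2-enal) | C=C(C)C=O | starting material
5 | (1S)-1-methyl-4-(propan-2-yl)cyclohex-3-ene-1-carbaldehyde | O=C[C@@]1(C)CCC(C(C)C)=CC1 | intermediate
6 | 2-methylallylmagnesium chloride | C=C(C)C[Mg]Cl | starting material
7 | 1-[(1S)-1-methyl-4-(propan-2-yl)cyclohex-3-en-1-yl]-3-methylbut-3-en-1-ol (both carbinol epimers) | C=C(C)CC(O)[C@@]1(C)CCC(C(C)C)=CC1 | intermediate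
8 | 1-[(1S)-1-methyl-4-(propan-2-yl)cyclohex-3-en-1-yl]-3-methylbut-3-en-1-one | C=C(C)CC(=O)[C@@]1(C)CCC(C(C)C)=CC1 | intermediate
9 | 3-methyl-1-[3-methyl-6-(propan-2-yl)-7-oxabicyclo[4.1.0]heptan-3-yl]but-3-en-1-one (quaternary carbon as in 8, epoxide diastereomers) | C=C(C)CC(=O)[C@@]1(C)CCC2(C(C)C)OC2C1 | intermediate
10 | (3S)-3,7-dimethyl-3-(3-methylbut-3-enoyl)-6-oxooctanal | O=CC[C@](C)(CCC(=O)C(C)C)C(=O)CC(C)=C | intermediate
11 | (1R,2R,5S)-2-hydroxy-5-methyl-5-(3-methylbut-3-enoyl)-2-(propan-2-yl)cyclopentane-1-carbaldehyde | C=C(C)CC(=O)[C@@]1(C)CC[C@@](O)(C(C)C)[C@@H]1C=O | intermediate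
12 | (1R,2R,5S)-5-methyl-5-[3-methyl-1-(trimethylsilyloxy)buta-1,3-dien-1-yl]-2-(propan-2-yl)-2-(trimethylsilyloxy)cyclopentane-1-carbaldehyde (bis-silyl dienol ether) | C=C(C)C=C(O[Si](C)(C)C)[C@@]1(C)CC[C@@](O[Si](C)(C)C)(C(C)C)[C@@H]1C=O | intermediate
13 | 4β,6α-bis(trimethylsilyloxy)dauc-8-en-10-one (bis-silyl aldol ether) | O=C1C=C(C)C[C@H](O[Si](C)(C)C)[C@@H]2[C@]1(C)CC[C@@]2(O[Si](C)(C)C)C(C)C | intermediate
14 | 4β,6α-dihydroxydauc-8-en-10-one (trans-fused, 1β-CH3, 5α-H) | O=C1C=C(C)C[C@H](O)[C@@H]2[C@]1(C)CC[C@@]2(O)C(C)C | intermediate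
15 | 4-[(tert-butyldimethylsilyl)oxy]benzoic acid | O=C(O)c1ccc(O[Si](C)(C)C(C)(C)C)cc1 | starting material
16 | 6α-{4-[(tert-butyldimethylsilyl)oxy]benzoyloxy}-4β-hydroxydauc-8-en-10-one | O=C1C=C(C)C[C@H](OC(=O)c2ccc(O[Si](C)(C)C(C)(C)C)cc2)[C@@H]2[C@]1(C)CC[C@@]2(O)C(C)C | intermediate
17 | 6α-{4-[(tert-butyldimethylsilyl)oxy]benzoyloxy}dauc-8-ene-4β,10β-diol | O[C@H]1C=C(C)C[C@H](OC(=O)c2ccc(O[Si](C)(C)C(C)(C)C)cc2)[C@@H]2[C@]1(C)CC[C@@]2(O)C(C)C | intermediate
18 | angelic acid ((Z)-2-methylbut-2-enoic acid) | C/C=C(/C)C(=O)O | starting material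
19 | (Z)-2-methylbut-2-enoic 2,4,6-trichlorobenzoic anhydride (mixed anhydride) | C/C=C(/C)C(=O)OC(=O)c1c(Cl)cc(Cl)cc1Cl | intermediate
20 | 10β-angeloyloxy-6α-{4-[(tert-butyldimethylsilyl)oxy]benzoyloxy}dauc-8-en-4β-ol | C/C=C(/C)C(=O)O[C@H]1C=C(C)C[C@H](OC(=O)c2ccc(O[Si](C)(C)C(C)(C)C)cc2)[C@@H]2[C@]1(C)CC[C@@]2(O)C(C)C | intermediate
21 | 10β-angeloyloxy-6α-(4-hydroxybenzoyloxy)dauc-8-en-4β-ol (CNP0273650.10) | C/C=C(/C)C(=O)O[C@H]1C=C(C)C[C@H](OC(=O)c2ccc(O)cc2)[C@@H]2[C@]1(C)CC[C@@]2(O)C(C)C | target

**Step count and risks**

Total step count: 11. Longest linear sequence: 11 steps (from 3-methylbut-1-yne).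

Steps most likely to fail:

Step 7. The one-pot enol silane formation may be spoiled by competing enolisation and silylation of the aldehyde (loss of the C5 configuration), or the facial selectivity at C6 may be poor.

Step 6. Catalyst control over the new C4 and C5 centers relative to the C1 quaternary center may be weak, or the acidic C9 methylene of the β,γ-unsaturated ketone may interfere (alkene migration, competing aldol addition, dehydration). In that case the ketone is introduced after the cyclopentane is closed and the aldol is run with substrate control as well. The fallback sets out from 7, which is silylated (TBSOTf, 2,6-lutidine, CH2Cl2) to the tert-butyldimethylsilyl ether F1 and cleaved as in step 5 through the epoxide F2 to the silyloxy keto aldehyde F3. This is cyclised with (R)-proline to the silyloxy cyclopentane carbaldehyde F4, in which the bulky silyloxy-bearing side chain on C1 should also force the formyl group to the opposite face. HF·pyridine (THF, 0 °C) then frees the hydroxy aldehyde F5, and Dess–Martin oxidation of its secondary alcohol brings the route back at 11.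

Step 10. Acylation of the hindered C10 hydroxyl may be sluggish, or the angelate may isomerise to the tiglate during activation. In that case the (Z)-alkene is built on the ester. The fallback sets out from 17, which is esterified (DCC, DMAP) with 2-[bis(2,2,2-trifluoroethoxy)phosphoryl]propanoic acid to the phosphonate ester F6. A Still–Gennari olefination with acetaldehyde (KN(SiMe3)2, 18-crown-6, THF, −78 °C) should then give the (Z)-2-methylbut-2-enoate and bring the route back at 20.

Further compounds
F1 | step 6 | tert-butyldimethylsilyl ether of 7 (both carbinol epimers) | C=C(C)CC(O[Si](C)(C)C(C)(C)C)[C@@]1(C)CCC(C(C)C)=CC1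
F2 | step 6 | ring epoxide of F1 (diastereomers) | C=C(C)CC(O[Si](C)(C)C(C)(C)C)[C@@]1(C)CCC2(C(C)C)OC2C1
F3 | step 6 | 3-[1-(tert-butyldimethylsilyloxy)-3-methylbut-3-enyl]-3,7-dimethyl-6-oxooctanal (quaternary carbon as in 10, both carbinol epimers) | O=CC[C@](C)(CCC(=O)C(C)C)C(O[Si](C)(C)C(C)(C)C)CC(C)=C
F4 | step 6 | 5-[1-(tert-butyldimethylsilyloxy)-3-methylbut-3-enyl]-2-hydroxy-5-methyl-2-(propan-2-yl)cyclopentane-1-carbaldehyde (ring centers as in 11) | C=C(C)CC(O[Si](C)(C)C(C)(C)C)[C@@]1(C)CC[C@@](O)(C(C)C)[C@@H]1C=O
F5 | step 6 | 2-hydroxy-5-(1-hydroxy-3-methylbut-3-enyl)-5-methyl-2-(propan-2-yl)cyclopentane-1-carbaldehyde (ring centers as in 11) | C=C(C)CC(O)[C@@]1(C)CC[C@@](O)(C(C)C)[C@@H]1C=O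
F6 | step 10 | 10β-{2-[bis(2,2,2-trifluoroethoxy)phosphoryl]propanoyloxy}-6α-{4-[(tert-butyldimethylsilyl)oxy]benzoyloxy}dauc-8-en-4β-ol | CC(C(=O)O[C@H]1C=C(C)C[C@H](OC(=O)c2ccc(O[Si](C)(C)C(C)(C)C)cc2)[C@@H]2[C@]1(C)CC[C@@]2(O)C(C)C)P(=O)(OCC(F)(F)F)OCC(F)(F)F
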